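## Structural features

The target is achiral and has no stereocentre: two identical, fully substituted benzene rings are joined through a CH2–O–CH2 chain, and there is no other ring. Numbering each ring from the carbon that carries the CH2 group (C1), bromine sits on C2, C3 and C6 and the catechol hydroxyls on C4 and C5, so C1 lies between two brominated carbons. The electron-poor catechols ionise easily and oxidise to ortho-quinones. The benzylic ether is para to the C4 hydroxyl, so it can ionise through a para-quinone methide under acid or once the phenoxide forms, and boron trihalides open it; the six aryl C–Br bonds in turn rule out hydrogenolysis and unselective halogen–metal exchange. The real difficulty is regiochemical: electrophilic substitution of a catechol fills the positions para to oxygen first, yet the carbon substituent must end up between two bromines on a ring with no other open position. In addition, an ether between two doubly ortho-substituted benzylic carbons has to be made without conditions that ionise it. The key step exploits the fact that in a 3,4,6-tribromocatechol diether the future C1 is the only C–H of the ring and is acidified by the bromines on C2 and C6, so a hindered magnesium amide can metalate only there. It also treats the CH2–O–CH2 chain as the skeleton of a bis(α-chloro) ether that accepts two such aryl nucleophiles.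

## Logic of the disconnections

**8 to 7.** The four catechol O–H bonds of 8 are traced back to four O–Si bonds in 7. Silicon is chosen because it is removed by buffered fluoride, without the boron or aluminium halides that would open the benzylic ether and without hydrogenolysis that would strip bromine. The gain is a neutral, non-oxidisable penultimate compound. The demand is that each phenoxide is protonated as soon as it is released.

**7 to 3 and 4.** Both aryl C1–CH2 bonds of 7 are cut in one operation, giving two identical arylmetal units 5 (each from one molecule of 3) and the two-carbon, one-oxygen bis-electrophile 4. The cut is placed there because C1 is the only hydrogen-bearing carbon of 3 and that hydrogen lies between two bromines, so metalation needs no directing group. All C–Br and C–O bonds of each ring are already in place. The whole skeleton is thereby reduced to one small arene used twice plus a linchpin. The demand is an organometallic with bromine on both ortho carbons that neither eliminates nor scrambles and that substitutes twice, through 6, on the same linchpin. An amide base instead of an exchange reagent, magnesium instead of lithium, and low temperature answer this.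

**3 to 2.** The two O–Si bonds of 3 are cut to the free catechol 2. Protection is introduced only here and directly as the group removed at the end, so no protecting-group exchange is needed. The demand is that both crowded oxygens are silylated.

**2 to 1.** The C4–Br bond of 2 is cut. In 1 the two open positions are equivalent by symmetry and each is para to a hydroxyl, so one electrophilic bromination can only give 2, and the remaining hydrogen lies between two bromines. This two-step access to 3 is preferred to a longer sequence through an aniline (exhaustive bromination, removal of nitrogen via a diazonium salt, ether cleavage, silylation). In that sequence the third bromine would have to enter meta to nitrogen on an already dibrominated, oxidation-prone ring, and a protecting-group exchange would be needed. The demand is that substitution stops after one bromine.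

## Other disconnections considered

Alternative 1: The cut goes through ring bonds C3–C4 and C5–C6 of both arenes. In the forward key step, bis[(2,4,5-tribromo-1,1-dioxothiophen-3-yl)methyl] ether A1 would add two molecules of vinylene carbonate A2 in Diels–Alder fashion, and each bridged adduct would lose its sulfonyl bridge as SO2, giving the bis(dihydrocatechol carbonate) A3 with a cis ring fusion at each carbonate. In its favour, the diene already carries all three bromines and the CH2–O–CH2 chain, the symmetrical dienophile removes any question of orientation, and the four sp3 centres of A3 vanish on aromatisation, so its diastereomers converge. No α-chloro ether and no organometallic next to a C–Br bond is needed; on these two points it is better than the chosen plan. Against it, A3 is at the wrong oxidation level and must lose two hydrogens per ring, while the easier aromatisation of a cis-dihydrocatechol derivative is β-elimination of one carbonate oxygen to a phenol, which would destroy the catechol. An electron-poor tribrominated diene with a weakly electron-rich dienophile is expected to need forcing conditions, and A1 itself requires S-oxidation of a very electron-poor thiophene. In comparison, on structure both plans are two-directional and use the symmetry of 8 equally. On mechanism, the chosen plan keeps the ring aromatic throughout, whereas here the decisive risk is moved to the aromatisation. On step economy, several steps to A1 plus cycloaddition, dehydrogenation and carbonate hydrolysis compare poorly with four steps in the chosen plan.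

Alternative 2: The cut is the C5–O bond of each ring, so the second catechol oxygen is introduced last. In the forward key step, bis[2,3,5,6-tetrabromo-4-(methoxymethoxy)benzyl] ether A4 would undergo one bromine–magnesium exchange per ring next to the acetal oxygen with iPrMgCl·LiCl, and borylation followed by peroxide oxidation would then give bis[2,3,6-tribromo-5-hydroxy-4-(methoxymethoxy)benzyl] ether A5. In its favour, C3 and C5 of A4 are equivalent, so a single exchange ortho to the acetal gives one product whichever of these bromines reacts, the acetal oxygen can guide the reagent by chelation, and hydroxylation of arylmetals through borates is dependable. The central ether can be made without 4, which is an advantage over the chosen plan. Against it, exactly one of four bromines per ring must exchange, in competition with exchange at C2 or C6 next to the benzylic oxygen and with a second exchange, and the arylmagnesium again has an ortho bromine. The acetal of A5 must be removed with acid from a para-oxygenated benzylic ether, the conditions under which that ether ionises, and installing the acetal needs an α-chloro ether of its own, so the hazard is not really avoided. In comparison, on structure it is the equal of the chosen plan in symmetry and two-directionality. On mechanism, its site selectivity rests on a kinetic preference among several bromines, whereas the chosen plan has a single C–H. On step economy, exhaustive bromination, ether formation, protection, the key step and deprotection make it no shorter, and its acidic endgame is weaker than buffered fluoride.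

Alternative 3: The cut goes through ring bonds C6–C1 and C2–C3 of both arenes. In the forward key step, two equivalents of 2,5-dibromo-3,4-dimethoxythiophene 1,1-dioxide A6 would add across the two alkynes of bis(3-bromoprop-2-ynyl) ether A7 and lose the sulfonyl bridge as SO2, giving bis(2,3,6-tribromo-4,5-dimethoxybenzyl) ether A8. In its favour, the diene is symmetrical, so the orientation of the unsymmetrical alkyne does not matter, and one step sets all six substituents of each ring at the aromatic oxidation level, which is better than Alternative 1. A7 is one alkyne bromination away from a catalogue dialkyne, so the central ether is bought and not made. No 4 and no organometallic is needed; on hazard it is better than the chosen plan. Against it, A8 carries four methyl ethers whose removal needs a boron trihalide or a comparable Lewis acid, which is expected to cleave the benzylic ether to benzylic bromides as well; this is the reason the chosen plan uses silyl protection. A silyloxy analogue of A6 is not an obvious compound. Thiophene dioxides are electron-poor dienes, so a bromoalkyne that is neither electron-rich nor strained is expected to need high temperature, and two cycloadditions must succeed on one molecule. In comparison, on structure it is the equal of the chosen plan in symmetry. On mechanism, the chosen plan relies on a more secure class of bond-forming event and a much safer deprotection. On step economy, the two are about equal (two steps to A6, one to A7, the key step and a demethylation).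

Key step: step 3

Remark: 1 is taken to be a catalogue compound; 4 is a regulated carcinogen and is handled only as a solution in a closed system and used as the limiting reagent.

## Steps

Step 1
Reactants: 1 3,6-dibromobenzene-1,2-diol (3,6-dibromocatechol)
Product: 2 3,4,6-tribromobenzene-1,2-diol
Conditions: Br2 (1.0 equiv, dropwise), AcOH/CH2Cl2, 0 °C → rt
Reagents that add atoms: bromine, BrBr
Why: Electrophilic aromatic bromination of a catechol; the two open positions of 1 are equivalent and each is para to a hydroxyl, so the first bromine can only give 2. The new bromine flanks the last C–H and lowers its reactivity, so slow addition of one equivalent at low temperature should stop at the tribromide, and the HBr formed keeps the catechol from being oxidised to a quinone.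

Step 2
Reactants: 2 3,4,6-tribromobenzene-1,2-diol
Product: 3 1,2,5-tribromo-3,4-bis(tert-butyldimethylsilyloxy)benzene
Conditions: TBSCl (2.6 equiv), imidazole (5 equiv), DMF, rt → 40 °C
Reagents that add atoms: tert-butyldimethylsilyl chloride, CC(C)(C)[Si](C)(C)Cl
Why: Silylation of phenols with a silyl chloride and imidazole; the acidic bromophenols react as phenoxides, and 2,6-disubstituted phenols of this kind still accept the tert-butyldimethylsilyl group in DMF with mild warming. Silyl ethers are chosen because they survive amide bases and arylmagnesium reagents and are later removed by fluoride without a Lewis acid.

Step 3
Reactants: 3 1,2,5-tribromo-3,4-bis(tert-butyldimethylsilyloxy)benzene (first of 2 equiv); 3 1,2,5-tribromo-3,4-bis(tert-butyldimethylsilyloxy)benzene (second of 2 equiv); 4 bis(chloromethyl) ether (1 equiv)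
Product: 7 bis[2,3,6-tribromo-4,5-bis(tert-butyldimethylsilyloxy)benzyl] ether, via arylmagnesium chloride 5 (not isolated), via chloromethyl benzyl ether 6 (not isolated)
Conditions: TMPMgCl·LiCl (1.1 equiv per 3), THF, −20 → 0 °C; then 4 (0.45 equiv per 3, toluene solution, closed system), −40 °C → rt; aq NH3/NH4Cl quench
Reagents that add atoms: none
Why: Two molecules of 3 are each deprotonatively magnesiated to 5, and the two molecules of 5 then alkylate one molecule of the bis(α-chloro) ether 4 in succession, so both aryl C1–CH2 bonds are formed on one linchpin. TMPMgCl·LiCl, a hindered non-nucleophilic amide whose aggregates are broken up by LiCl, removes the only ring proton of 3, which is acidified inductively by the bromines on both neighbouring carbons, and because the base is an amide and not an alkylmagnesium no bromine–magnesium exchange competes. The resulting 5 has a largely covalent C–Mg bond, so below 0 °C neither β-elimination to an aryne nor bromine migration is expected, and no silyl shift can occur because magnesium is meta and para, not ortho, to the silyloxy groups. Assisted by the Lewis-acidic magnesium salts, 4 ionises to a small oxocarbenium ion that the hindered aryl nucleophile can capture to give 6, and 6 is again an α-chloro ether that ionises in the same way and is arylated by the second molecule of 5 to give 7. The closest known reactions are the magnesiation of polyhaloarenes with TMP-magnesium amides and the long-known alkylation of Grignard reagents by chloromethyl ethers, including the formation of symmetrical ethers from 4. No ring is closed and no stereocentre is formed. The selectivity needed is the site of metalation, secured by the single C–H of 3, and complete double substitution, secured by a slight excess of 5 over the two reactive positions of 4 so that 6 cannot remain, which also ensures that the carcinogenic 4 is consumed before the ammoniacal quench. The liberated 2,2,6,6-tetramethylpiperidine is too hindered to compete with 5 for the oxocarbenium ions at low temperature.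

Step 4
Reactants: 7 bis[2,3,6-tribromo-4,5-bis(tert-butyldimethylsilyloxy)benzyl] ether
Product: 8 bis(2,3,6-tribromo-4,5-dihydroxybenzyl) ether (target)
Conditions: TBAF (4.4 equiv), AcOH (6 equiv), THF, 0 °C, argon; pH 4 aqueous work-up, EtOAc
Reagents that add atoms: none
Why: Fluoride-induced cleavage of aryl silyl ethers; the electron-poor aryloxides leave readily from silicon, and the AcOH buffer protonates each phenoxide as it is released, so the C4 phenoxide cannot expel the benzylic oxygen through a para-quinone methide and the catechols are not left as oxidisable anions. The aryl bromides and the dibenzylic ether are inert to buffered fluoride in THF, and an alcohol-free work-up avoids solvolysis of the para-hydroxybenzylic ether.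

## Compound list

1 | 3,6-dibromobenzene-1,2-diol | Oc1c(O)c(Br)ccc1Br | starting material
2 | 3,4,6-tribromobenzene-1,2-diol | Oc1c(O)c(Br)c(Br)cc1Br | intermediate
3 | 1,2,5-tribromo-3,4-bis(tert-butyldimethylsilyloxy)benzene | CC(C)(C)[Si](C)(C)Oc1c(O[Si](C)(C)C(C)(C)C)c(Br)cc(Br)c1Br | intermediate
4 | bis(chloromethyl) ether | ClCOCCl | starting material
5 | [2,3,6-tribromo-4,5-bis(tert-butyldimethylsilyloxy)phenyl]magnesium chloride, LiCl complex | CC(C)(C)[Si](C)(C)Oc1c(O[Si](C)(C)C(C)(C)C)c(Br)c([Mg]Cl)c(Br)c1Br | intermediate
6 | chloromethyl 2,3,6-tribromo-4,5-bis(tert-butyldimethylsilyloxy)benzyl ether | CC(C)(C)[Si](C)(C)Oc1c(O[Si](C)(C)C(C)(C)C)c(Br)c(COCCl)c(Br)c1Br | intermediate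
7 | bis[2,3,6-tribromo-4,5-bis(tert-butyldimethylsilyloxy)benzyl] ether | CC(C)(C)[Si](C)(C)Oc1c(O[Si](C)(C)C(C)(C)C)c(Br)c(COCc2c(Br)c(O[Si](C)(C)C(C)(C)C)c(O[Si](C)(C)C(C)(C)C)c(Br)c2Br)c(Br)c1Br | intermediate
8 | bis(2,3,6-tribromo-4,5-dihydroxybenzyl) ether | Oc1c(O)c(Br)c(COCc2c(Br)c(O)c(O)c(Br)c2Br)c(Br)c1Br | target

## Step count and least certain steps

Total step count: 4. Longest linear sequence: 4 steps (1 → 2 → 3 → 7 → 8); 4 enters at step 3, where two molecules of 3 are used per molecule of 4.

**Step 3 (key step).**
- What may go wrong: the doubly ortho-brominated, electron-poor arylmagnesium is a weak nucleophile. Substitution may stall after the first arylation, or the oxocarbenium ions may be diverted by the liberated amine or by ring-opening of THF. Warming to compensate invites aryne formation and bromine migration. Slow metalation can first be answered within the same chemistry by the stronger bis-amide (TMP)2Mg·2LiCl.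
- Fallback: the ether is built through C–O instead of C–C bond formation. Setting out from 3, magnesiation as in step 3 to 5 and quenching with DMF should give, after mildly acidic work-up, 2,3,6-tribromo-4,5-bis(tert-butyldimethylsilyloxy)benzaldehyde F1. Reductive homo-etherification of this aldehyde with Et3SiH and catalytic TMSOTf in CH2Cl2 (−78 → 0 °C) joins two aldehyde molecules through an oxocarbenium ion that the silane reduces. This would return to the route at 7 without any use of 4.

**Step 4.**
- What may go wrong: a C4 phenoxide that is not protonated at once can expel the benzylic oxygen through a para-quinone methide, which breaks or solvolyses the central ether. The catechol anions can be oxidised by air. Separating the polar tetraphenol from ammonium salts may cost material.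
- Fallback: silicon is exchanged for acetyl before the phenols are set free. Setting out from 7, CsF and Ac2O in DMF (0 °C → rt) should convert each silyl ether directly into the acetate, the phenoxide being acylated as it forms, to give bis(4,5-diacetoxy-2,3,6-tribromobenzyl) ether F2, a neutral compound that can be purified. Aminolysis of these activated aryl esters with NH4OAc in aqueous THF at room temperature, close to neutrality, would return to the route at 8.

**Step 2.**
- What may go wrong: silylation may stall after the first silyl group because of crowding between the ortho bromine and the neighbouring silyloxy group. Silyl may also be lost by hydrolysis from the acidic bromophenol on work-up or on silica.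
- Fallback: both oxygens are tied to one silicon. Setting out from 2, tBu2Si(OTf)2 and 2,6-lutidine in CH2Cl2 (0 °C) should give 4,5,7-tribromo-2,2-di-tert-butyl-1,3,2-benzodioxasilole F3. Under the conditions of step 3 this would be magnesiated to (4,6,7-tribromo-2,2-di-tert-butyl-1,3,2-benzodioxasilol-5-yl)magnesium chloride F4. Two molecules of that reagent would alkylate 4, through chloromethyl (4,6,7-tribromo-2,2-di-tert-butyl-1,3,2-benzodioxasilol-5-yl)methyl ether F5, to give bis[(4,6,7-tribromo-2,2-di-tert-butyl-1,3,2-benzodioxasilol-5-yl)methyl] ether F6. Buffered fluoride as in step 4 would then return to the route at 8.

## Further compounds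

F1 | step 3 | 2,3,6-tribromo-4,5-bis(tert-butyldimethylsilyloxy)benzaldehyde | CC(C)(C)[Si](C)(C)Oc1c(O[Si](C)(C)C(C)(C)C)c(Br)c(C=O)c(Br)c1Br
F2 | step 4 | bis(4,5-diacetoxy-2,3,6-tribromobenzyl) ether | CC(=O)Oc1c(OC(C)=O)c(Br)c(COCc2c(Br)c(OC(C)=O)c(OC(C)=O)c(Br)c2Br)c(Br)c1Br
F3 | step 2 | 4,5,7-tribromo-2,2-di-tert-butyl-1,3,2-benzodioxasilole | CC(C)(C)[Si]1(C(C)(C)C)Oc2c(Br)c(Br)cc(Br)c2O1
F4 | step 2 | (4,6,7-tribromo-2,2-di-tert-butyl-1,3,2-benzodioxasilol-5-yl)magnesium chloride | CC(C)(C)[Si]1(C(C)(C)C)Oc2c(Br)c(Br)c([Mg]Cl)c(Br)c2O1
F5 | step 2 | chloromethyl (4,6,7-tribromo-2,2-di-tert-butyl-1,3,2-benzodioxasilol-5-yl)methyl ether | CC(C)(C)[Si]1(C(C)(C)C)Oc2c(Br)c(Br)c(COCCl)c(Br)c2O1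
F6 | step 2 | bis[(4,6,7-tribromo-2,2-di-tert-butyl-1,3,2-benzodioxasilol-5-yl)methyl] ether | CC(C)(C)[Si]1(C(C)(C)C)Oc2c(Br)c(Br)c(COCc3c(Br)c(Br)c4O[Si](C(C)(C)C)(C(C)(C)C)Oc4c3Br)c(Br)c2O1
A1 | alternative 1 | bis[(2,4,5-tribromo-1,1-dioxothiophen-3-yl)methyl] ether | O=S1(=O)C(Br)=C(COCC2=C(Br)S(=O)(=O)C(Br)=C2Br)C(Br)=C1Br
A2 | alternative 1 | vinylene carbonate (1,3-dioxol-2-one) | O=C1OC=CO1
A3 | alternative 1 | bis[(4,6,7-tribromo-2-oxo-3a,7a-dihydro-1,3-benzodioxol-5-yl)methyl] ether, each ring cis-fused, one diastereomer drawn | O=C1O[C@H]2C(Br)=C(COCC3=C(Br)[C@H]4OC(=O)O[C@H]4C(Br)=C3Br)C(Br)=C(Br)[C@H]2O1
A4 | alternative 2 | bis[2,3,5,6-tetrabromo-4-(methoxymethoxy)benzyl] ether | COCOc1c(Br)c(Br)c(COCc2c(Br)c(Br)c(OCOC)c(Br)c2Br)c(Br)c1Br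
A5 | alternative 2 | bis[2,3,6-tribromo-5-hydroxy-4-(methoxymethoxy)benzyl] ether | COCOc1c(O)c(Br)c(COCc2c(Br)c(O)c(OCOC)c(Br)c2Br)c(Br)c1Br
A6 | alternative 3 | 2,5-dibromo-3,4-dimethoxythiophene 1,1-dioxide | COC1=C(Br)S(=O)(=O)C(Br)=C1OC
A7 | alternative 3 | bis(3-bromoprop-2-ynyl) ether | BrC#CCOCC#CBr
A8 | alternative 3 | bis(2,3,6-tribromo-4,5-dimethoxybenzyl) ether | COc1c(OC)c(Br)c(COCc2c(Br)c(OC)c(OC)c(Br)c2Br)c(Br)c1Br
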